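- The ash run shows how J behaves with 2.5 mM of X, and the new flask repeats it with half the J.

| setting | ash | flask |
|---|---|---|
| J | 1 M (fed, over 4.0 h) | 0.50 M (fed, over 4.0 h) |
| X | 2.5 mM | 2.5 mM |
| remark | run made earlier |  |
| time |  | 6.0 d |

ash run (percent of the J charged)

| time / h | J / % | Q / % |
|---|---|---|
| 2.50 | 41 | 8 |
| 4.00 | 63 | 17 |
| 5.00 | 56 | 26 |
| 8.00 | 45 | 44 |
| 12.0 | 25 | 59 |
| 20.0 | 14 | 82 |
| 30.0 | 8 | 96 |

(readings scatter by 2 percentage points)

- what has gone from J into another species counts as reacted, even if it can come back
- percentages count the whole charge, also what has not yet gone in
- the reaction counts as stopped when no species that holds the J changes by six tenths of a point or more over the second half of the time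

1. at 6.0 d, what has stopped the reaction, if anything has (it is still moving / all of J has reacted / no working catalyst is left / forward and back rates have come level)
2. how much of the J has reacted by 6.0 d
3. how much Q there is at 6.0 d, in percent of the J charged

- In the first hours of the ash run, J piles up: at the end of the feed, 4.00 h, c(J) reads 63% and c(Q) reads 17%, so about 20.0% of the charge sits in something unseen. By 30.0 h that gap has closed within the scatter.
- In the middle, c(J) reads 45% at 8.00 h and 14% at 20.0 h. Replacing that stretch by one mean exponential gives 7.12 h, the tail half-life: the time in which c(J) halves on average once the feed is over.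
- To check that mean, I reckon the same way from 20.0 h to 30.0 h and get 12.4 h, longer than the mean. The curve seems to flatten, though a scatter of 2 percentage points leaves that loose.
- At the end, a first-order curve in percent ignores the charge of J as long as X stays the same, so I carry the half-life to the flask, which gets 19.7 half-lives after its feed. Taken alone, that leaves no measurable J, but the flattening makes me expect J to stop at a level above zero and below the last ash reading, 8%, with forward and back rates level.
- The forecast differs from me on the stop: it says all of J has reacted, with 99.5% reacted and 98% of Q, and holds that “neither a back reaction nor catalyst death is clearly shown”.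
- In the flask, forward and back rates have come level, with 97.1% reacted and 95.9% of Q. The forecast's two percentages hold within their margins; its stop does not.

    L ⇌ X + Q (K = 7.60 M, k = 14000 h⁻¹)
    E ⇌ L (K = 13.0, k = 210 h⁻¹)
    J → D (k = 1.90 × 10⁻⁴ h⁻¹)
    J + X ⇌ E (K = 0.330 M⁻¹, k = 870 M⁻¹ h⁻¹)
    J ⇌ Z (K = 0.330, k = 1.10 h⁻¹)

- Striking out the reverse step, E to J + X, lifts conversion from 97.1% to 100% and turns the answer on the stop, so this flask holds c(J) at 2.94% at 6.00 d, against 2.96% at 3.00 d, although 19.7 half-lives of 7.12 h have passed. So I apply the tail half-life to the excess of J over that level. The neighbour with 6.3 × 10⁻⁴ M of X has a quarter of the catalyst; I assume the half-life stretches in that ratio, to 28.3 h, and with this flask's level and the ash reading at the end of the feed as a stand-in for the starting excess I reckon 4.97% of J, while at 6.00 d that neighbour holds 4.0%.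

The runs stem from a simulated flask with made-up constants; scatter was added.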